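**Plan**

- Numbering: C1 (benzoyl bridgehead), C2(=O), C3 (quaternary), C4(=O), C5 (geranyl bridgehead), C6H2, C7H, C8Me2, C9 (bridging C=O); C10H2–C11H links C7 to C3; ring D is C3, C11, C12Me2, C13(=O), C14H2.
- Enabling feature: ring A (C1, C9, C5, C6, C7, C8) is a cyclohexanone whose C9–C1–C8–C7 part can pre-exist as a gem-dimethylcyclobutanone, with C5=C6 as an olefin held on C1 through C2–C3–C4. That four-membered ketone is the one found in chrysanthenone.
- Cuts, in retrosynthetic order: C1–COPh; C9–C5 and C6–C7 together (rings A and B); C3–C4; C3–C14 (ring D); C11–C12; C3=C11 (seven-membered ring).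
- Forward: verbenone → chrysanthenone (cyclobutanone) → bridged cycloheptenone (ozonolysis, aldol) → ring D (Michael addition, enolate coupling) → enone arm on C3 → rings A and B by rhodium insertion → benzoyl on C1.
- Stereochemistry: C7 and C1 come from (1S,5S)-verbenone; C11 and C3 are set by attack anti to the C8 gem-dimethyl bridge; C5 is fixed by the framework in the key step.

Key step: step 14

Remark: commercial (1S,5S)-(−)-verbenone is taken to be of high enantiomeric purity, and the photochemical shift is stopped at partial conversion so that this purity is kept.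
Remark: 16 and 17 are carried as C3 epimers (C3 is planarised in step 12) and 18 as C4 epimers (erased in step 13); the cage atom numbers above are used for all intermediates.

**Route**

Step 1
Reactants: 1 geranyl bromide, (2E)-1-bromo-3,7-dimethylocta-2,6-diene
Product: 2 tert-butyl (4E)-5,9-dimethyldeca-4,8-dienoate
Conditions: tert-butyl acetate, LiN(iPr)2, THF, −78 °C; then 1, −78 to 0 °C
Reagents that add atoms: tert-butyl acetate, CC(=O)OC(C)(C)C
Why: SN2 alkylation of the lithium ester enolate by the primary allylic bromide is fast at low temperature, the tert-butyl ester suppresses Claisen self-condensation, and the E olefin is not touched.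

Step 2
Reactants: 2 tert-butyl (4E)-5,9-dimethyldeca-4,8-dienoate
Product: 3 (4E)-5,9-dimethyldeca-4,8-dienal
Conditions: iBu2AlH (1.1 equiv), toluene, −78 °C; aqueous work-up
Reagents that add atoms: none
Why: Partial ester reduction with iBu2AlH should stop at the tetrahedral aluminium hemiacetal at −78 °C, which releases the aldehyde on work-up.

Step 3
Reactants: 3 (4E)-5,9-dimethyldeca-4,8-dienal
Product: 4 (4E)-5,9-dimethyl-2-methylidenedeca-4,8-dienal
Conditions: 37% aq. formaldehyde, pyrrolidine (10 mol %), propanoic acid (10 mol %), i-PrOH, 45 °C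
Reagents that add atoms: formaldehyde, C=O
Why: Amine/acid-catalysed α-methylenation (Mannich condensation then elimination) converts an α-unbranched aldehyde into the 2-substituted acrolein under near-neutral conditions, which should spare the skipped diene.

Step 4
Reactants: 5 3-methylbutan-2-one
Product: 6 trimethyl[(3-methylbut-2-en-2-yl)oxy]silane
Conditions: Me3SiCl, NaI, Et3N, MeCN, rt
Reagents that add atoms: chlorotrimethylsilane, C[Si](C)(C)Cl
Why: Enol silylation with Me3SiI formed in situ under equilibrating conditions should give the more substituted, tetrasubstituted silyl enol ether.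

Step 5
Reactants: 7 (1S,5S)-verbenone, (1S,5S)-4,6,6-trimethylbicyclo[3.1.1]hept-3-en-2-one
Product: 8 (1R,5S)-chrysanthenone, (1R,5S)-2,7,7-trimethylbicyclo[3.1.1]hept-2-en-6-one
Conditions: hν (medium-pressure Hg lamp, Pyrex filter), cyclohexane, rt, partial conversion
Reagents that add atoms: none
Why: In this photochemical 1,3-alkyl shift the CMe2 carbon migrates suprafacially from C5 to C3 of the enone, C1 of verbenone is untouched and becomes the CH2-bearing bridgehead (future C7), and the second bridgehead (future C1) follows from the bicyclic constraint.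

Step 6
Reactants: 8 (1R,5S)-chrysanthenone
Product: 9 (1R,5S)-2,7,7-trimethylspiro[bicyclo[3.1.1]hept-2-ene-6,2'-[1,3]dioxolane]
Conditions: 1,2-bis(trimethylsilyloxy)ethane, Me3SiOTf (5 mol %), CH2Cl2, −78 to −20 °C
Reagents that add atoms: 1,2-bis(trimethylsilyloxy)ethane, C[Si](C)(C)OCCO[Si](C)(C)C
Why: Noyori ketalisation of the strained four-membered ketone is favourable at low temperature, leaves the trisubstituted olefin alone, and protects C9 from retro-Claisen opening in the basic step 8.

Step 7
Reactants: 9 (1R,5S)-2,7,7-trimethylspiro[bicyclo[3.1.1]hept-2-ene-6,2'-[1,3]dioxolane]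
Product: 11 2-[(1S,3S)-3-acetyl-2,2-dimethyl-5,8-dioxaspiro[3.4]octan-1-yl]acetaldehyde, via ozonide 10 (not isolated)
Conditions: O3, CH2Cl2, −78 °C; then PPh3, −78 °C to rt
Reagents that add atoms: ozone, [O-][O+]=O
Why: Ozonolysis of the only olefin with reductive work-up gives the methyl ketone (C2, C3) and the aldehyde (C11) held cis on the cyclobutane, and no stereocentre is touched.

Step 8
Reactants: 11 2-[(1S,3S)-3-acetyl-2,2-dimethyl-5,8-dioxaspiro[3.4]octan-1-yl]acetaldehyde
Product: 13 (1S,6S)-8,8-dimethylbicyclo[4.1.1]oct-3-ene-2,7-dione, via ketal enone 12 (not isolated)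
Conditions: KOH, MeOH, 0 °C to rt; then 2 M HCl, THF, rt
Reagents that add atoms: water, O
Why: In this intramolecular aldol condensation only the methyl carbon C3 can reach the aldehyde C11 without forming a bicyclo[2.1.1] ring, which closes the cis-cycloheptenone (C1 equilibrates and only the cis isomer cyclises), and aqueous acid then hydrolyses the ketal to give back the flat C9 carbonyl bridge.

Step 9
Reactants: 13 (1S,6S)-8,8-dimethylbicyclo[4.1.1]oct-3-ene-2,7-dione; 6 trimethyl[(3-methylbut-2-en-2-yl)oxy]silane
Product: 15 (1S,4R,6S)-8,8-dimethyl-4-(2-methyl-3-oxobutan-2-yl)bicyclo[4.1.1]octane-2,7-dione, via trimethylsilyl enol ether 14 (not isolated)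
Conditions: 6 (1.5 equiv), HNTf2 (5 mol %), CH2Cl2, −78 °C; then 1 M HCl, THF
Reagents that add atoms: none
Why: In this Mukaiyama–Michael addition (catalyst Me3SiNTf2 formed in situ) the enol silane attacks C11 from the face of the flat C9 carbonyl bridge, anti to the syn methyl group of the C8 bridge, which sets C11 and forms the C11–C12 bond next to a quaternary carbon.

Step 10
Reactants: 15 (1S,4R,6S)-8,8-dimethyl-4-(2-methyl-3-oxobutan-2-yl)bicyclo[4.1.1]octane-2,7-dione
Product: 16 tricyclic trione: 2,2-dimethylcyclopentanone ring D (C3, C14, C13, C12, C11) fused at C3–C11 to the 8,8-dimethylbicyclo[4.1.1]octane-2,9-dione core (C3–H epimers)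
Conditions: LiN(iPr)2 (2.3 equiv), THF, −78 to −40 °C; then CuCl2 (2.2 equiv), DMF, −78 °C to rt
Reagents that add atoms: none
Why: Intramolecular oxidative enolate coupling of the dilithium dienolate (C3 and C14 are the only enolisable carbons, since C1 and C7 are bridgeheads and C12 is quaternary) should close ring D through the C3–C14 bond in a 5-exo sense; any reversible aldol of the mono-enolate is drained by the second deprotonation.

Step 11
Reactants: 16 tricyclic trione (C3–H epimers)
Product: 17 C13 triisopropylsilyl enol ether of 16 (C13=C14; C3–H epimers)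
Conditions: iPr3SiOTf (1.05 equiv), Et3N, CH2Cl2, −78 to 0 °C
Reagents that add atoms: triisopropylsilyl trifluoromethanesulfonate, CC(C)[Si](C(C)C)(C(C)C)OS(=O)(=O)C(F)(F)F
Why: Soft enolisation and O-silylation should take the trisubstituted C13=C14 enol of the cyclopentanone in preference to the tetrasubstituted ring-fusion enol of C2, which masks C13 for steps 12 to 15 and leaves C3–H as the only enolisable position.

Step 12
Reactants: 17 C13 triisopropylsilyl enol ether of 16; 4 (4E)-5,9-dimethyl-2-methylidenedeca-4,8-dienal
Product: 18 aldol adduct: C3 quaternary with the CH(OH)–C(=CH2)–CH2-geranyl arm on the C9 face (C4 epimers)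
Conditions: LiN(iPr)2 (1.1 equiv), THF, −78 °C; then 4, −78 °C; AcOH quench at −78 °C
Reagents that add atoms: none
Why: In this aldol addition the only possible lithium enolate (C2/C3) adds 1,2 to the non-enolisable enal, and the aldehyde should enter C3 from the face of the C9 carbonyl bridge, anti to the syn methyl of C8, which makes ring D trans-fused and places the arm over C9; the cold acidic quench limits retro-aldol and attack of the alkoxide on C9.

Step 13
Reactants: 18 aldol adduct (C4 epimers)
Product: 19 insertion precursor: 2-geranylpropenoyl arm on C3 of the ring-D-fused bicyclo[4.1.1]octane-2,9-dione, C13 as triisopropylsilyl enol ether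
Conditions: Dess–Martin periodinane, CH2Cl2, 0 °C to rt
Reagents that add atoms: none
Why: Dess–Martin oxidation converts the hindered allylic carbinol into the enone under neutral conditions and removes the C4 stereocentre, with no epimerisable centre present.

Step 14
Reactants: 19 insertion precursor
Product: 20 debenzoyl cage (hydrogen on C1), C13 as triisopropylsilyl enol ether
Conditions: [Rh(C2H4)2Cl]2 (5 mol %), P[3,5-(CF3)2C6H3]3 (20 mol %), 1,4-dioxane, 120 °C, sealed tube
Reagents that add atoms: none
Why: Proposed new method: the monovalent rhodium centre should add oxidatively into the strained C9–C7 bond to give a five-membered acyl(alkyl) complex of trivalent rhodium, the 1,1-disubstituted enone olefin held over C9 by the C2–C3–C4 tether then inserts (C7 migrating to the unsubstituted terminus C6 as in a conjugate addition), and reductive elimination from the rhodium enolate joins C9 to C5. The closest known reaction type is the rhodium-catalysed intramolecular carboacylation of olefins by cyclobutanones ("cut-and-sew"), established for olefins tethered through the β-carbon of the four-membered ring and, as far as can be recalled, for α-tethered alkynes that give bicyclo[3.3.1]nonenones; an α-tethered olefin on a 2-acylcyclobutanone is untested. Ring B (C1, C2, C3, C4, C5, C9) closes in a 6-exo sense at the internal olefin carbon C5, and ring A (C1, C9, C5, C6, C7, C8) arises as a two-carbon enlargement of the four-membered ring, so that C9 becomes the one-atom bridge of a bridged [4+2] adduct. The only new stereocentre, C5, is dictated by the framework, because C5 must bond to C9 and, through C6, to C7 on the face of the former four-membered ring, and C7 reacts with retention because rhodium takes the place of C9. The step needs cleavage of C9–C7 and not of the ketone-activated C9–C1 bond, and the C9-to-C5, C7-to-C6 orientation: only the C9–C7 rhodacycle can reach the olefin through the three-atom tether and form six-membered rings, addition at C9–C1 is reversible and unproductive, and the electron-poor phosphine without an amine co-catalyst should hold back decarbonylation and retro-Claisen opening.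

Step 15
Reactants: 20 debenzoyl cage, C13 as triisopropylsilyl enol ether
Product: 21 C1-benzoyl cage, C13 as triisopropylsilyl enol ether
Conditions: lithium 2,2,6,6-tetramethylpiperidide (1.3 equiv), THF, −78 °C; then PhCOCl, −78 to −40 °C
Reagents that add atoms: benzoyl chloride, O=C(Cl)c1ccccc1
Why: In this bridgehead deprotonation and C-acylation, C1–H between the C2 and C9 carbonyls is the most acidic proton once C13 is masked, and the pyramidal bridgehead carbanion should be acylated at carbon with the only configuration the cage allows.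

Step 16
Reactants: 21 C1-benzoyl cage, C13 as triisopropylsilyl enol ether
Product: 22 target CNP0110281.1
Conditions: HF·pyridine, THF, 0 °C to rt
Reagents that add atoms: none
Why: Acidic fluoride cleavage of the silyl enol ether frees the C13 ketone without base, so the non-enolisable triketone and the geranyl olefins should survive.

**Compound list**

1 | geranyl bromide, (2E)-1-bromo-3,7-dimethylocta-2,6-diene | CC(C)=CCC/C(C)=C/CBr | starting material
2 | tert-butyl (4E)-5,9-dimethyldeca-4,8-dienoate | CC(C)=CCC/C(C)=C/CCC(=O)OC(C)(C)C | intermediate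
3 | (4E)-5,9-dimethyldeca-4,8-dienal | CC(C)=CCC/C(C)=C/CCC=O | intermediate
4 | (4E)-5,9-dimethyl-2-methylidenedeca-4,8-dienal | CC(C)=CCC/C(C)=C/CC(=C)C=O | intermediate
5 | 3-methylbutan-2-one | CC(C)C(C)=O | starting material
6 | trimethyl[(3-methylbut-2-en-2-yl)oxy]silane | CC(C)=C(C)O[Si](C)(C)C | intermediate
7 | (1S,5S)-verbenone, (1S,5S)-4,6,6-trimethylbicyclo[3.1.1]hept-3-en-2-one | CC1=CC(=O)[C@H]2C[C@@H]1C2(C)C | starting material
8 | (1R,5S)-chrysanthenone, (1R,5S)-2,7,7-trimethylbicyclo[3.1.1]hept-2-en-6-one | CC1=CC[C@@H]2C(=O)[C@H]1C2(C)C | intermediate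
9 | (1R,5S)-2,7,7-trimethylspiro[bicyclo[3.1.1]hept-2-ene-6,2'-[1,3]dioxolane] | CC1=CC[C@@H]2C3(OCCO3)[C@H]1C2(C)C | intermediate
10 | ozonide of 9 (1,2,4-trioxolane across the former olefin; new acetal centres unassigned) | CC12OC(OO1)C[C@@H]3C4(OCCO4)[C@H]2C3(C)C | intermediate (not isolated)
11 | 2-[(1S,3S)-3-acetyl-2,2-dimethyl-5,8-dioxaspiro[3.4]octan-1-yl]acetaldehyde | O=CC[C@@H]1C2(OCCO2)[C@H](C(C)=O)C1(C)C | intermediate
12 | (1S,6S)-8,8-dimethylspiro[bicyclo[4.1.1]oct-3-ene-7,2'-[1,3]dioxolan]-2-one | O=C1C=CC[C@@H]2C3(OCCO3)[C@H]1C2(C)C | intermediate (not isolated)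
13 | (1S,6S)-8,8-dimethylbicyclo[4.1.1]oct-3-ene-2,7-dione | O=C1C=CC[C@@H]2C(=O)[C@H]1C2(C)C | intermediate
14 | C2 trimethylsilyl enol ether of 15 (C2=C3) | CC(=O)C(C)(C)[C@@H]1C[C@@H]2C(=O)[C@H](C(O[Si](C)(C)C)=C1)C2(C)C | intermediate (not isolated)
15 | (1S,4R,6S)-8,8-dimethyl-4-(2-methyl-3-oxobutan-2-yl)bicyclo[4.1.1]octane-2,7-dione | CC(=O)C(C)(C)[C@@H]1C[C@@H]2C(=O)[C@H](C(=O)C1)C2(C)C | intermediate
16 | tricyclic trione, ring D fused at C3–C11 to the bicyclo[4.1.1]octane-2,9-dione (C3–H epimers) | C12CC(=O)C(C)(C)[C@@H]1C[C@@H]3C(=O)[C@H](C2=O)C3(C)C | intermediate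
17 | C13 triisopropylsilyl enol ether of 16 (C3–H epimers) | C12C=C(O[Si](C(C)C)(C(C)C)C(C)C)C(C)(C)[C@@H]1C[C@@H]3C(=O)[C@H](C2=O)C3(C)C | intermediate
18 | aldol adduct, C3 quaternary, arm CH(OH)–C(=CH2)–CH2-geranyl (C4 epimers) | CC(C)=CCC/C(C)=C/CC(=C)C(O)[C@]12C=C(O[Si](C(C)C)(C(C)C)C(C)C)C(C)(C)[C@@H]1C[C@@H]3C(=O)[C@H](C2=O)C3(C)C | intermediate
19 | insertion precursor, 2-geranylpropenoyl arm on C3, C13 silyl enol ether | CC(C)=CCC/C(C)=C/CC(=C)C(=O)[C@]12C=C(O[Si](C(C)C)(C(C)C)C(C)C)C(C)(C)[C@@H]1C[C@@H]3C(=O)[C@H](C2=O)C3(C)C | intermediate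
20 | debenzoyl cage (hydrogen on C1), C13 silyl enol ether | CC(C)=CCC/C(C)=C/C[C@@]12C[C@H]3C[C@H]4C(C)(C)C(O[Si](C(C)C)(C(C)C)C(C)C)=C[C@]4(C1=O)C(=O)[C@@H](C2=O)C3(C)C | intermediate
21 | C1-benzoyl cage, C13 silyl enol ether | CC(C)=CCC/C(C)=C/C[C@@]12C[C@H]3C[C@H]4C(C)(C)C(O[Si](C(C)C)(C(C)C)C(C)C)=C[C@]4(C1=O)C(=O)[C@@](C(=O)c1ccccc1)(C2=O)C3(C)C | intermediate
22 | CNP0110281.1 | CC(C)=CCC/C(C)=C/C[C@@]12C[C@H]3C[C@H]4C(C)(C)C(=O)C[C@]4(C1=O)C(=O)[C@@](C(=O)c1ccccc1)(C2=O)C3(C)C | target

Total step count: 16
Longest linear sequence: 12 steps (7 to 22, steps 5 to 16)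

**Steps most likely to fail**

1. Step 14 (rhodium insertion). What may go wrong: oxidative addition at the ketone-activated C9–C1 bond, decarbonylation to a cyclopropane, or metal-hydride isomerisation of the skipped diene before the olefin inserts. Fallback, from 17 (with 3) back to 20, by two one-carbon diazo homologations in place of the insertion. Aldol addition of the lithium enolate of 17 to aldehyde 3 would give the carbinol F1, and Dess–Martin oxidation the saturated ketone F2, in which C5H2 is the only enolisable position. Detrifluoroacetylative Regitz diazo transfer (LiN(SiMe3)2, CF3CO2CH2CF3; then MeSO2N3, Et3N) through the trifluoroacetyl ketone F3 would give the α-diazo ketone F4. CH2N2 (Et2O/MeOH, 0 °C) would then enlarge the four-membered ketone by C6, with migration of C7 (the α-carbon without an acyl group), to the cyclopentanone diazo ketone F5. Finally Sc(OTf)3 (CH2Cl2, −78 °C to rt) should let the diazo carbon C5 add to C9 and C6 shift from C9 to C5 with loss of nitrogen, an intramolecular Tiffeneau–Demjanov-type ring enlargement that closes rings B and A and gives 20.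

2. Step 12 (aldol at C3). What may go wrong: retro-aldol on warming, addition of the C4 alkoxide to the strained C9 carbonyl followed by retro-Claisen opening of the four-membered ring, or attack on the face of the gem-dimethyl bridge. Fallback, from 17 (with 4) directly to 19, by acyl transfer instead of aldol and oxidation. Pinnick oxidation of 4 (NaClO2, NaH2PO4, 2-methylbut-2-ene) would give (4E)-5,9-dimethyl-2-methylidenedeca-4,8-dienoic acid F6, and 1H-benzotriazole/SOCl2 the N-acylbenzotriazole F7. The lithium enolate of 17 would then be C-acylated by F7 at −78 °C to give 19, so that no alkoxide is formed and step 13 is not needed.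

3. Step 15 (bridgehead benzoylation). What may go wrong: slow acyl transfer to the hindered bridgehead carbanion, so that the anion is protonated or the acid chloride is consumed by the amide base or at oxygen. Fallback, from 20 back to 21, by addition and oxidation instead of acylation. The lithiated cage would be trapped with benzaldehyde, a smaller and more reactive electrophile, to give the bridgehead carbinol F8, and Dess–Martin oxidation would then give 21.

**Further compounds**

F1 | step 14 | aldol adduct of 17 with 3, arm CH(OH)–CH2–CH2-geranyl... written as C4 carbinol with saturated C5H2 (C4 epimers) | CC(C)=CCC/C(C)=C/CCC(O)[C@]12C=C(O[Si](C(C)C)(C(C)C)C(C)C)C(C)(C)[C@@H]1C[C@@H]3C(=O)[C@H](C2=O)C3(C)C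
F2 | step 14 | C4 ketone with saturated C5H2–geranyl arm | CC(C)=CCC/C(C)=C/CCC(=O)[C@]12C=C(O[Si](C(C)C)(C(C)C)C(C)C)C(C)(C)[C@@H]1C[C@@H]3C(=O)[C@H](C2=O)C3(C)C
F3 | step 14 | C5 trifluoroacetyl derivative of F2 (not isolated, C5 epimers) | CC(C)=CCC/C(C)=C/CC(C(=O)C(F)(F)F)C(=O)[C@]12C=C(O[Si](C(C)C)(C(C)C)C(C)C)C(C)(C)[C@@H]1C[C@@H]3C(=O)[C@H](C2=O)C3(C)C
F4 | step 14 | C5 diazo ketone, four-membered ketone intact | CC(C)=CCC/C(C)=C/CC(=[N+]=[N-])C(=O)[C@]12C=C(O[Si](C(C)C)(C(C)C)C(C)C)C(C)(C)[C@@H]1C[C@@H]3C(=O)[C@H](C2=O)C3(C)C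
F5 | step 14 | C5 diazo ketone after enlargement to the C9–C6H2–C7 cyclopentanone | CC(C)=CCC/C(C)=C/CC(=[N+]=[N-])C(=O)[C@]12C=C(O[Si](C(C)C)(C(C)C)C(C)C)C(C)(C)[C@@H]1C[C@@H]3CC(=O)[C@H](C2=O)C3(C)C
F6 | step 12 | (4E)-5,9-dimethyl-2-methylidenedeca-4,8-dienoic acid | CC(C)=CCC/C(C)=C/CC(=C)C(=O)O
F7 | step 12 | 1-[(4E)-5,9-dimethyl-2-methylidenedeca-4,8-dienoyl]-1H-benzotriazole | CC(C)=CCC/C(C)=C/CC(=C)C(=O)n1nnc2ccccc12
F8 | step 15 | bridgehead carbinol, C1–CH(OH)Ph cage with C13 silyl enol ether (carbinol epimers) | CC(C)=CCC/C(C)=C/C[C@@]12C[C@H]3C[C@H]4C(C)(C)C(O[Si](C(C)C)(C(C)C)C(C)C)=C[C@]4(C1=O)C(=O)[C@@](C(O)c1ccccc1)(C2=O)C3(C)C
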